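**Retrosynthetic overview** (ring numbering of the target: C1 = carbonyl carbon, C2=C3 the double bond with the nonadecyl chain on C3, C4–C6 the three methylenes)

- 3-Nonadecylcyclohex-2-en-1-one is traced back to its C4 phosphorus ylide, from which phosphorus is removed by hydrolysis.
- Key disconnection: the C5–C6 and C3–C4 bonds, the two bonds that tie the C4–C5 ethano unit into the ring, are formed together in an anionic [4+2] annulation of an open-chain β-(methylsulfanyl) enone with vinyltriphenylphosphonium bromide. This two-carbon unit is an acceptor at C5 and then, as the ylide, a donor at C4.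
- Enabling feature: the enone C1(=O)–C2=C3 of the ring makes C6 (α′ to the carbonyl) a donor and C3 (the β-carbon) an acceptor, and these two atoms flank C4–C5 in a 1,4 relation. A methylsulfanyl leaving group on C3 keeps the enone oxidation level in the precursor.
- The acyclic precursor comes from a nonadecyl cuprate and a ketene dithioacetal (chain–C3 bond). The cyclohexenone is the only ring and is closed in the key step, C5–C6 first and C3–C4 second.

Key step: step 2

Remark: the C3=C4 double bond of 5 is drawn E; its geometry should not matter, because this carbon becomes ring carbon C3 and either isomer can reach the conformation needed for ring closure.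

**Step 1**
Reactants: 1 1-bromononadecane; 2 4,4-bis(methylsulfanyl)but-3-en-2-one
Product: 5 (3E)-4-(methylsulfanyl)tricos-3-en-2-one, via nonadecylmagnesium bromide 3 (not isolated), via bromomagnesium dinonadecylcuprate 4 (not isolated)
Conditions: 1 (2.2 equiv), Mg, THF, 50 °C; CuI (1.1 equiv), −30 °C; 2 (1.0 equiv), −40 → 0 °C; aq. NH4Cl
Reagents that add atoms: none
Why: Conjugate addition–elimination of a magnesium homocuprate to an α-oxo ketene dithioacetal should replace one methylsulfanyl group by the nonadecyl chain and, with one equivalent of cuprate at low temperature, stop at the vinylogous thioester; no stereocentre is formed.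

**Step 2**
Reactants: 5 (3E)-4-(methylsulfanyl)tricos-3-en-2-one; 6 ethenyl(triphenyl)phosphonium bromide (vinyltriphenylphosphonium bromide)
Product: 10 3-nonadecyl-4-(triphenyl-λ5-phosphanylidene)cyclohex-2-en-1-one, via lithium dienolate 7 (not isolated), via open-chain ylide 8 (not isolated), via ring phosphonium thiolate 9 (not isolated)
Conditions: LiN(iPr)2 (1.05 equiv), THF (0.02 M), −78 °C; 6 (1.05 equiv, solid), −78 → 23 °C, then 50 °C; aq. NaHCO3
Reagents that add atoms: none
Why: Proposed new method: kinetic deprotonation of the methyl group of 5 (the future ring C6, the only position α to the carbonyl) gives the cross-conjugated enolate 7, which adds to the CH2 terminus of 6 in a Michael addition and so forms the C5–C6 bond together with a non-stabilised ylide at the future C4 (8). The ylide carbon then attacks the sulfur-bearing β-carbon of the vinylogous thioester in a 6-endo-trig addition–elimination, which forms the C3–C4 bond, closes the cyclohexenone ring and expels methanethiolate; the thiolate deprotonates the ring phosphonium salt 9 at C4 to give the carbonyl-stabilised ylide 10. The closest known reaction types are the one-pot Michael addition/intramolecular Wittig annulations of lithium enolates with vinyltriphenylphosphonium bromide, the 1,4-addition of non-stabilised phosphorus ylides to enoates in cyclopropanations, and the addition–elimination of carbon nucleophiles at β-(alkylsulfanyl) enones. No stereocentre remains in 10, because C4 becomes trigonal on deprotonation. The step needs α′- over γ-deprotonation, which kinetic amide base at −78 °C on a methyl ketone should secure, and 1,4- over 1,2-attack of the ylide, which the substrate secures because attack at the carbonyl would close a four-membered ring while the β-carbon is activated and carries the leaving group; high dilution should hold back the intermolecular Wittig reaction.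

**Step 3**
Reactants: 10 3-nonadecyl-4-(triphenyl-λ5-phosphanylidene)cyclohex-2-en-1-one
Product: 11 3-nonadecylcyclohex-2-en-1-one
Conditions: NaOH (2 M aq.), EtOH, 80 °C
Reagents that add atoms: none
Why: Alkaline hydrolysis of a carbonyl-stabilised phosphonium ylide: water protonates C4, hydroxide adds to phosphorus, and the hydroxyphosphorane should expel the ring dienolate as the best carbanion leaving group, which is protonated under the equilibrating basic conditions to the conjugated enone, with formation of triphenylphosphine oxide as the driving force.

**Compound list**

1 | 1-bromononadecane | CCCCCCCCCCCCCCCCCCCBr | starting material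
2 | 4,4-bis(methylsulfanyl)but-3-en-2-one | CC(=O)C=C(SC)SC | starting material
3 | nonadecylmagnesium bromide | CCCCCCCCCCCCCCCCCCC[Mg]Br | intermediate
4 | bromomagnesium dinonadecylcuprate, (C19H39)2CuMgBr | CCCCCCCCCCCCCCCCCCC[Cu-]CCCCCCCCCCCCCCCCCCC.[Mg+]Br | intermediate
5 | (3E)-4-(methylsulfanyl)tricos-3-en-2-one | CC(=O)/C=C(/SC)CCCCCCCCCCCCCCCCCCC | intermediate
6 | ethenyl(triphenyl)phosphonium bromide | C=C[P+](c1ccccc1)(c1ccccc1)c1ccccc1.[Br-] | starting material
7 | lithium (3E)-4-(methylsulfanyl)tricosa-1,3-dien-2-olate | [Li]OC(=C)/C=C(/SC)CCCCCCCCCCCCCCCCCCC | intermediate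
8 | (5E)-6-(methylsulfanyl)-1-(triphenyl-λ5-phosphanylidene)pentacos-5-en-4-one | CCCCCCCCCCCCCCCCCCC/C(SC)=C\C(=O)CCC=P(c1ccccc1)(c1ccccc1)c1ccccc1 | intermediate
9 | (2-nonadecyl-4-oxocyclohex-2-en-1-yl)triphenylphosphonium methanethiolate, racemic | CCCCCCCCCCCCCCCCCCCC1=CC(=O)CCC1[P+](c1ccccc1)(c1ccccc1)c1ccccc1.C[S-] | intermediate
10 | 3-nonadecyl-4-(triphenyl-λ5-phosphanylidene)cyclohex-2-en-1-one | CCCCCCCCCCCCCCCCCCCC1=CC(=O)CCC1=P(c1ccccc1)(c1ccccc1)c1ccccc1 | intermediate
11 | 3-nonadecylcyclohex-2-en-1-one | CCCCCCCCCCCCCCCCCCCC1=CC(=O)CCC1 | target

**Step count and risks**

Total step count: 3. Longest linear sequence: 3 steps (from 1).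

Steps most likely to fail:

1. Step 2 (proposed new method). The open-chain ylide may be used up by intermolecular Wittig olefination or by proton transfer before it closes the ring, or the enolate formed on ring closure may expel triphenylphosphine by three-membered ring closure instead of expelling the thiolate. The fallback sets out from 5 and returns at 11, passing by 10, and uses known reaction types. Kinetic enolisation of 5 with LiN(iPr)2 and TMSCl at −78 °C should give the silyl dienol ether {[(3E)-4-(methylsulfanyl)tricosa-1,3-dien-2-yl]oxy}trimethylsilane F1, a 1-sulfanyl-3-silyloxy diene. A Diels–Alder reaction of this diene with phenyl vinyl sulfone in toluene at 110 °C would form the same two ring bonds. Dilute HCl and then Et3N should cleave the silyl enol ether and eliminate methanethiol to give 3-nonadecyl-4-(phenylsulfonyl)cyclohex-2-en-1-one F2. Reductive desulfonylation with Al(Hg) in wet THF and a short treatment with DBU should then give 11.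

2. Step 3. Cleavage of the C4–P bond of the stabilised ylide may be slow, a phenyl group may be lost from phosphorus in place of the ring carbanion, or the enone may condense with itself in hot base. The fallback sets out from 10 and returns at 11. Protonation of 10 with HBr in CH2Cl2 should give (2-nonadecyl-4-oxocyclohex-2-en-1-yl)triphenylphosphonium bromide F3. Its C–P bond would be cleaved reductively with Zn in acetic acid, as is known for acylmethyl phosphonium salts, and equilibration with DBU should give 11.

3. Step 1. A second substitution of the remaining methylsulfanyl group, direct addition to the ketone carbonyl, or poor solubility of the long-chain cuprate at low temperature may lower the efficiency. The fallback sets out from 1 and returns at 5. Alkylation of LiC≡CH·H2NCH2CH2NH2 with 1 in DMSO/THF should give henicos-1-yne F4. Deprotonation with n-BuLi and acylation with N-methoxy-N-methylacetamide should give tricos-3-yn-2-one F5. Conjugate addition of NaSMe in MeOH/THF at 0 °C should then give 5, for which the double-bond geometry is again of no consequence.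

**Further compounds**

F1 | step 2 | {[(3E)-4-(methylsulfanyl)tricosa-1,3-dien-2-yl]oxy}trimethylsilane | C=C(O[Si](C)(C)C)/C=C(/SC)CCCCCCCCCCCCCCCCCCC
F2 | step 2 | 3-nonadecyl-4-(phenylsulfonyl)cyclohex-2-en-1-one, racemic | CCCCCCCCCCCCCCCCCCCC1=CC(=O)CCC1S(=O)(=O)c1ccccc1
F3 | step 3 | (2-nonadecyl-4-oxocyclohex-2-en-1-yl)triphenylphosphonium bromide, racemic | CCCCCCCCCCCCCCCCCCCC1=CC(=O)CCC1[P+](c1ccccc1)(c1ccccc1)c1ccccc1.[Br-]
F4 | step 1 | henicos-1-yne | C#CCCCCCCCCCCCCCCCCCCC
F5 | step 1 | tricos-3-yn-2-one | CC(=O)C#CCCCCCCCCCCCCCCCCCCC
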